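The earlier runs and the new flask were generated by integration with made-up constants; the scatter is artificial.

At early times I read how the material arriving in J and L divided between them; late on I read how fast J drained away; then I joined the two ends.

| flask | G | remark | time |
|---|---|---|---|
| green | 2.3 M | the very flask that is asked about, followed so far |  |
| teal | 1.5 M | run made earlier |  |
| flask | 2.3 M |  | 12 h |

| run | time / h | J / % | L / % |
|---|---|---|---|
| green | 0.333 | 15.4 | 24.7 |
| green | 0.500 | 19.9 | 36.0 |
| green | 0.833 | 30.5 | 53.2 |
| green | 1.33 | 34.0 | 61.5 |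
| green | 2.00 | 32.5 | 67.1 |
| green | 3.00 | 26.0 | 71.7 |
| green | 5.00 | 21.7 | 76.1 |
| teal | 0.333 | 14.5 | 24.6 |
| teal | 0.500 | 22.4 | 38.9 |
| teal | 0.833 | 28.5 | 53.9 |
| teal | 1.33 | 31.4 | 61.8 |
| teal | 2.00 | 31.9 | 66.0 |
| teal | 3.00 | 27.2 | 72.4 |
| teal | 5.00 | 21.1 | 78.4 |

(scatter of a reading: 1 percentage point)

1. time up to 12 h at which J stands highest
2. the amount of J, in percent of the G charged, at that time

- percentages count the G that a species holds: one Q counts as two
- what may be going on: G -> D; E <-> J; G <-> X; D -> E; E -> L; 2 G -> Q

1. Green (2.3 M) and teal (1.5 M) ran alike within the scatter, so I pooled them as fractions of the charge.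
2. In the first two readings of each run, J held a share s = 36.8% of J + L. At 0.500 h, J + L stood at 58.6%, so I took that time as the average arrival.
3. I then read the drain of J two ways. The slope from 3.00 h to 5.00 h gave 0.109 /h. The fall from s at 0.500 h to the pooled 5.00 h reading gave λ = 0.120 /h, the fraction of J lost per hour once the feed is over. They share one reading and part by 0.0110 /h. I kept the second, whose span is longer; its half-life is 5.76 h.
4. The fraction W of the charge held outside J and L fell from 16.9% to 5.65% between the pooled 0.833 h and 1.33 h readings, a time constant τ = 0.452 h.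
5. J peaks where feed sW/τ equals drain λJ, at W = 4.84%. I reckoned that at 1.40 h, with J = 33.0%.

The forecast, reached by a different route, gave 1.55 h and 33.3%: “Sketching a curve through these”.

The flask gave 1.37 h and 32.3%.

    G → D (k = 0.00280 /s)
    E ⇌ J (K = 19.0, k = 0.00120 /s)
    G ⇌ X (K = 2.90, k = 0.0300 /s)
    D → E (k = 0.00650 /s)
    E → L (k = 0.00190 /s)
    2 G → Q (k = 1.40 × 10⁻⁶ /M/s)

In the green flask, G had fallen to 0.807% by 1.37 h while E fed J and L. From then to 12.0 h, J, the resting state of the pair E and J, drained through E into L, ending at 7.86% beside E at 0.162%. My half-life stood above the 5.01 h of the slowest mode at 12.0 h, so from 18.0% at 6.00 h it gave 8.76% against that 7.86%. Carried on to 30.0 h it gave 0.906%, and the neighbouring flask read at that time held J at 0.653%.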